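**Retrosynthetic overview**
1. The ten-membered carbocycle is the last ring formed: a Ni-catalysed, Cr-mediated alkenyl iodide–aldehyde (Nozaki–Hiyama–Kishi) closure at C8–C9 (cyclodeca[b]furan numbering), then oxidation to the enone and desilylation.
2. The seco-aldehyde comes from a Cr-catalysed allylation that joins fragment A (bromomethylbutenolide carrying the (Z)-iodoalkene) to fragment B (α-acyloxy aldehyde). It forms C3a–C4, both new stereocentres and the α-methylene lactone.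
3. Fragment A: butenolide by ring-closing metathesis of a 2-(bromomethyl)acrylate; its carbinol from (R)-epichlorohydrin, ethynyltrimethylsilane and a sulfonium ylide; the (Z)-iodoalkene by anti-carbometalation.
4. Fragment B: syn-crotylation of crotonaldehyde with cis-2-butene, early esterification with fragment C, hydroboration, silylation, ozonolysis.
5. Fragment C (the oxirane, first ring formed): Sharpless epoxidation of tiglyl alcohol, then oxidation to the acid.

Assumption: the SMILES is read as (3aR,4R,5R,6S,9Z,11aR) with a (2R,3S) cis-dimethyl epoxy ester, and (R)-epichlorohydrin, cis-2-butene and 2-(bromomethyl)acrylic acid are taken as commercial.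

**Route**

Step 1
Reactants: 1 (2E)-2-methylbut-2-en-1-ol
Product: 2 [(2S,3S)-2,3-dimethyloxiran-2-yl]methanol
Conditions: Ti(OiPr)4 (5 mol %), L-(+)-diisopropyl tartrate (6 mol %), t-BuOOH, 4 Å MS, CH2Cl2, −20 °C
Reagents that add atoms: tert-butyl hydroperoxide CC(C)(C)OO
Why: Katsuki–Sharpless asymmetric epoxidation; the L-(+)-tartrate complex delivers oxygen to the face that gives the (2S,3S) epoxide, and the E alkene fixes the cis-dimethyl relationship.

Step 2
Reactants: 2 [(2S,3S)-2,3-dimethyloxiran-2-yl]methanol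
Product: 3 (2R,3S)-2,3-dimethyloxirane-2-carboxylic acid
Conditions: RuCl3·xH2O (2 mol %), NaIO4, CCl4/MeCN/H2O, rt
Reagents that add atoms: water O
Why: RuO4-catalysed (Sharpless) oxidation of a primary alcohol to the acid leaves the epoxide untouched; the descriptor at C2 changes only through the priority rules.

Step 3
Reactants: 4 (2E)-but-2-enal; 5 (2Z)-but-2-ene
Product: 10 (3S,4S,5E)-3-methylhepta-1,5-dien-4-ol, via (Z)-but-2-enylpotassium 6 (not isolated), via methoxyborate complex 7 (not isolated), via (Z)-crotyldiisopinocampheylborane 8 (not isolated), via dienyl borinate 9 (not isolated)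
Conditions: KOtBu, n-BuLi, THF, −78 to −45 °C; (+)-Ipc2BOMe [from (−)-α-pinene], −78 °C; BF3·OEt2; then 4, −78 °C; NaOH, H2O2, 0 °C to rt
Reagents that add atoms: none
Why: Brown asymmetric crotylboration through a closed chair transition state; the Z-crotyl unit gives the syn methyl/hydroxyl pair and the (−)-α-pinene-derived isopinocampheyl groups direct addition to the Re face of the enal, setting both centres (3S,4S).

Step 4
Reactants: 3 (2R,3S)-2,3-dimethyloxirane-2-carboxylic acid; 10 (3S,4S,5E)-3-methylhepta-1,5-dien-4-ol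
Product: 12 (3S,4S,5E)-3-methylhepta-1,5-dien-4-yl (2R,3S)-2,3-dimethyloxirane-2-carboxylate, via mixed anhydride 11 (not isolated)
Conditions: 2,4,6-Cl3C6H2COCl, Et3N, THF, rt; then 10, DMAP, toluene, rt
Reagents that add atoms: none
Why: Yamaguchi esterification is suited to a hindered α,α-disubstituted acid and a secondary alcohol; no stereocentre is touched.

Step 5
Reactants: 12 (3S,4S,5E)-3-methylhepta-1,5-dien-4-yl (2R,3S)-2,3-dimethyloxirane-2-carboxylate
Product: 14 (3S,4R,5E)-1-hydroxy-3-methylhept-5-en-4-yl (2R,3S)-2,3-dimethyloxirane-2-carboxylate, via B-alkyl-9-borabicyclononane 13 (not isolated)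
Conditions: 9-BBN-H, THF, 0 °C to rt; then H2O2, aq NaOAc, 0 °C
Reagents that add atoms: hydrogen peroxide OO
Why: Anti-Markovnikov hydroboration–oxidation; 9-BBN reacts with the monosubstituted alkene far faster than with the 1,2-disubstituted one, and buffered peroxide spares the ester and epoxide (the 4R label is a priority change only).

Step 6
Reactants: 14 (3S,4R,5E)-1-hydroxy-3-methylhept-5-en-4-yl (2R,3S)-2,3-dimethyloxirane-2-carboxylate
Product: 15 (3S,4R,5E)-3-methyl-1-[(triethylsilyl)oxy]hept-5-en-4-yl (2R,3S)-2,3-dimethyloxirane-2-carboxylate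
Conditions: Et3SiCl, imidazole, CH2Cl2, 0 °C
Reagents that add atoms: chlorotriethylsilane CC[Si](Cl)(CC)CC
Why: Standard silylation of a primary alcohol; the silyl ether later serves as a masked aldehyde.

Step 7
Reactants: 15 (3S,4R,5E)-3-methyl-1-[(triethylsilyl)oxy]hept-5-en-4-yl (2R,3S)-2,3-dimethyloxirane-2-carboxylate
Product: 17 (2R,3S)-3-methyl-1-oxo-5-[(triethylsilyl)oxy]pentan-2-yl (2R,3S)-2,3-dimethyloxirane-2-carboxylate, via ozonide 16 (not isolated)
Conditions: O3, CH2Cl2, −78 °C; then PPh3, −78 °C to rt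
Reagents that add atoms: ozone [O-][O+]=O
Why: Ozonolysis with reductive work-up cleaves the only alkene; the α-acyloxy aldehyde is used crude to avoid epimerisation.

Step 8
Reactants: 18 (2R)-2-(chloromethyl)oxirane; 19 ethynyl(trimethyl)silane
Product: 21 (2R)-1-chloro-5-(trimethylsilyl)pent-4-yn-2-ol, via lithium (trimethylsilyl)acetylide 20 (not isolated)
Conditions: n-BuLi, THF, −78 °C; BF3·OEt2; then 18, −78 °C
Reagents that add atoms: none
Why: BF3-promoted (Yamaguchi) alkynylation opens the epoxide at its unsubstituted carbon; the chiral-pool stereocentre is not touched.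

Step 9
Reactants: 21 (2R)-1-chloro-5-(trimethylsilyl)pent-4-yn-2-ol
Product: 23 (3R)-6-(trimethylsilyl)hex-1-en-5-yn-3-ol, via silylpropargyl oxirane 22 (not isolated)
Conditions: Me3S+ I−, n-BuLi, THF, −10 °C to rt
Reagents that add atoms: trimethylsulfonium iodide C[S+](C)C.[I-]
Why: The ylide first closes the chlorohydrin to the epoxide, then opens it at CH2 and loses Me2S (Corey–Chaykovsky-type one-carbon homologation to an allylic alcohol); the carbinol centre is retained.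

Step 10
Reactants: 23 (3R)-6-(trimethylsilyl)hex-1-en-5-yn-3-ol
Product: 24 (3R)-hex-1-en-5-yn-3-ol
Conditions: K2CO3, MeOH, rt
Reagents that add atoms: none
Why: Methanolysis of the alkynyl C–Si bond frees the terminal alkyne needed for carbometalation.

Step 11
Reactants: 24 (3R)-hex-1-en-5-yn-3-ol
Product: 28 (3R,5Z)-6-iodo-5-methylhexa-1,5-dien-3-ol, via aluminium alkoxide 25 (not isolated), via (E)-alkenylalane 26 (not isolated), via cyclic (Z)-alkenylalane 27 (not isolated)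
Conditions: Me3Al (3 equiv), Cp2ZrCl2 (25 mol %), ClCH2CH2Cl, rt; reflux 72 h; then I2, THF, −30 to 0 °C; aq Na2S2O3, potassium sodium tartrate
Reagents that add atoms: trimethylaluminium C[Al](C)C; iodine II
Why: Negishi zirconium-catalysed syn-carboalumination of the alkyne, then chelation-driven thermal isomerisation to the six-membered alkoxide-bound (Z)-alkenylalane (net anti-carbometalation), and iodinolysis with retention, place iodine cis to the CH2 group.

Step 12
Reactants: 28 (3R,5Z)-6-iodo-5-methylhexa-1,5-dien-3-ol; 29 2-(bromomethyl)prop-2-enoic acid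
Product: 31 (3R,5Z)-6-iodo-5-methylhexa-1,5-dien-3-yl 2-(bromomethyl)prop-2-enoate, via O-acylisourea 30 (not isolated)
Conditions: i-PrN=C=N-i-Pr, DMAP (5 mol %), CH2Cl2, 0 °C
Reagents that add atoms: none
Why: Steglich esterification at low temperature with little DMAP limits displacement of the allylic bromide; the stereocentre is untouched.

Step 13
Reactants: 31 (3R,5Z)-6-iodo-5-methylhexa-1,5-dien-3-yl 2-(bromomethyl)prop-2-enoate
Product: 32 (5R)-3-(bromomethyl)-5-[(2Z)-3-iodo-2-methylprop-2-en-1-yl]furan-2(5H)-one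
Conditions: second-generation Grubbs catalyst RuCl2(=CHPh)(H2IMes)(PCy3) (5 mol %), CH2Cl2, 40 °C, 0.01 M
Reagents that add atoms: none
Why: Ring-closing metathesis between the vinyl group and the acrylate gives the five-membered butenolide; the hindered trisubstituted iodoalkene does not take part.

Step 14
Reactants: 32 (5R)-3-(bromomethyl)-5-[(2Z)-3-iodo-2-methylprop-2-en-1-yl]furan-2(5H)-one; 17 (2R,3S)-3-methyl-1-oxo-5-[(triethylsilyl)oxy]pentan-2-yl (2R,3S)-2,3-dimethyloxirane-2-carboxylate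
Product: 34 (1R,2R,3S)-1-{(2R,3S)-2-[(2Z)-3-iodo-2-methylprop-2-en-1-yl]-4-methylidene-5-oxooxolan-3-yl}-3-methyl-1,5-bis[(triethylsilyl)oxy]pentan-2-yl (2R,3S)-2,3-dimethyloxirane-2-carboxylate, via allylchromium species 33 (not isolated)
Conditions: CrCl2 (10 mol %), L* (11 mol %; 3,6-di-tert-butyl-1,8-bis(4-isopropyl-4,5-dihydro-1,3-oxazol-2-yl)-9H-carbazole, the antipode that adds to the Re face of the aldehyde), i-Pr2NEt (30 mol %), Mn (3 equiv), Et3SiCl (2 equiv), THF, rt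
Reagents that add atoms: chlorotriethylsilane CC[Si](Cl)(CC)CC
Why: Proposed new method: a ligand-controlled, chromium-catalysed carbonyl allylation with a 3-(bromomethyl)butenolide as allyl donor; divalent chromium (regenerated by Mn) inserts only into the allylic C–Br bond (no nickel, so the alkenyl iodide is inert), the trivalent allylchromium adds through its γ-carbon (ring C4) in a closed chair transition state, anti to the C5 side chain and with the aldehyde residue equatorial, which forms the C3a–C4 bond, the exocyclic methylene, the trans-lactone and the anti carbinol in one event, while the pincer ligand selects the Re face of the aldehyde and so reinforces the reagent's bias against the opposing Felkin preference of the α-acyloxy aldehyde; Et3SiCl turns the chromium alkoxide over and delivers the silyl ether directly; the closest known chemistry is the catalytic asymmetric Nozaki–Hiyama allylation with acyclic 2-(alkoxycarbonyl)allyl bromides and the stoichiometric zinc or indium Barbier reaction of bromomethylbutenolides.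

Step 15
Reactants: 34 (1R,2R,3S)-1-{(2R,3S)-2-[(2Z)-3-iodo-2-methylprop-2-en-1-yl]-4-methylidene-5-oxooxolan-3-yl}-3-methyl-1,5-bis[(triethylsilyl)oxy]pentan-2-yl (2R,3S)-2,3-dimethyloxirane-2-carboxylate
Product: 35 (1R,2R,3S)-1-{(2R,3S)-2-[(2Z)-3-iodo-2-methylprop-2-en-1-yl]-4-methylidene-5-oxooxolan-3-yl}-3-methyl-5-oxo-1-[(triethylsilyl)oxy]pentan-2-yl (2R,3S)-2,3-dimethyloxirane-2-carboxylate
Conditions: (COCl)2, DMSO, CH2Cl2, −78 to −40 °C; then Et3N, −78 to 0 °C
Reagents that add atoms: none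
Why: Under Swern conditions a primary triethylsilyl ether is cleaved and oxidised to the aldehyde in one operation while the hindered secondary silyl ether survives, so no separate deprotection is needed.

Step 16
Reactants: 35 (1R,2R,3S)-1-{(2R,3S)-2-[(2Z)-3-iodo-2-methylprop-2-en-1-yl]-4-methylidene-5-oxooxolan-3-yl}-3-methyl-5-oxo-1-[(triethylsilyl)oxy]pentan-2-yl (2R,3S)-2,3-dimethyloxirane-2-carboxylate
Product: 37 (3aS,4R,5R,6S,9Z,11aR)-8-hydroxy-6,10-dimethyl-3-methylidene-2-oxo-4-[(triethylsilyl)oxy]-2,3,3a,4,5,6,7,8,11,11a-decahydrocyclodeca[b]furan-5-yl (2R,3S)-2,3-dimethyloxirane-2-carboxylate (C8 epimers), via alkenylchromium species 36 (not isolated)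
Conditions: CrCl2 (10 equiv), NiCl2 (0.1 equiv), DMSO/THF, rt, 0.002 M
Reagents that add atoms: none
Why: Intramolecular Nozaki–Hiyama–Kishi coupling; nickel activates the alkenyl iodide with retention of the Z geometry, the alkenylchromium adds only to the aldehyde, and the new C8 carbinol centre is removed in the next step.

Step 17
Reactants: 37 (3aS,4R,5R,6S,9Z,11aR)-8-hydroxy-6,10-dimethyl-3-methylidene-2-oxo-4-[(triethylsilyl)oxy]-2,3,3a,4,5,6,7,8,11,11a-decahydrocyclodeca[b]furan-5-yl (2R,3S)-2,3-dimethyloxirane-2-carboxylate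
Product: 38 (3aS,4R,5R,6S,9Z,11aR)-6,10-dimethyl-3-methylidene-2,8-dioxo-4-[(triethylsilyl)oxy]-2,3,3a,4,5,6,7,8,11,11a-decahydrocyclodeca[b]furan-5-yl (2R,3S)-2,3-dimethyloxirane-2-carboxylate
Conditions: Dess–Martin periodinane, NaHCO3, CH2Cl2, 0 °C to rt
Reagents that add atoms: none
Why: Buffered Dess–Martin oxidation converts both allylic alcohol epimers into the (Z)-enone without touching the silyl ether, epoxide or lactone.

Step 18
Reactants: 38 (3aS,4R,5R,6S,9Z,11aR)-6,10-dimethyl-3-methylidene-2,8-dioxo-4-[(triethylsilyl)oxy]-2,3,3a,4,5,6,7,8,11,11a-decahydrocyclodeca[b]furan-5-yl (2R,3S)-2,3-dimethyloxirane-2-carboxylate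
Product: 39 (3aR,4R,5R,6S,9Z,11aR)-4-hydroxy-6,10-dimethyl-3-methylidene-2,8-dioxo-2,3,3a,4,5,6,7,8,11,11a-decahydrocyclodeca[b]furan-5-yl (2R,3S)-2,3-dimethyloxirane-2-carboxylate
Conditions: HF·pyridine, pyridine, THF, 0 °C
Reagents that add atoms: none
Why: Buffered fluoride desilylation frees the C4 hydroxyl under conditions that the glycidic ester, enone and α-methylene lactone tolerate (the 3aR label is a priority change only).

**Compound list**

1 | (2E)-2-methylbut-2-en-1-ol | C/C=C(\C)CO | starting material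
2 | [(2S,3S)-2,3-dimethyloxiran-2-yl]methanol | OC[C@]1(C)O[C@H]1C | intermediate
3 | (2R,3S)-2,3-dimethyloxirane-2-carboxylic acid | OC(=O)[C@]1(C)O[C@H]1C | intermediate
4 | (2E)-but-2-enal | C/C=C/C=O | starting material
5 | (2Z)-but-2-ene | C/C=C\C | starting material
6 | (2Z)-but-2-en-1-ylpotassium [in situ] | C/C=C\C[K] | intermediate
7 | potassium [(2Z)-but-2-en-1-yl](methoxy)bis[(1S,2R,3S,5S)-2,6,6-trimethylbicyclo[3.1.1]heptan-3-yl]borate [in situ] | [K+].C/C=C\C[B-](OC)([C@H]1C[C@H]2C[C@@H]([C@@H]1C)C2(C)C)[C@H]1C[C@H]2C[C@@H]([C@@H]1C)C2(C)C | intermediate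
8 | [(2Z)-but-2-en-1-yl]bis[(1S,2R,3S,5S)-2,6,6-trimethylbicyclo[3.1.1]heptan-3-yl]borane [in situ] | C/C=C\CB([C@H]1C[C@H]2C[C@@H]([C@@H]1C)C2(C)C)[C@H]1C[C@H]2C[C@@H]([C@@H]1C)C2(C)C | intermediate
9 | (3S,4S,5E)-3-methylhepta-1,5-dien-4-yl bis[(1S,2R,3S,5S)-2,6,6-trimethylbicyclo[3.1.1]heptan-3-yl]borinate [in situ] | C=C[C@H](C)[C@@H](OB([C@H]1C[C@H]2C[C@@H]([C@@H]1C)C2(C)C)[C@H]1C[C@H]2C[C@@H]([C@@H]1C)C2(C)C)/C=C/C | intermediate
10 | (3S,4S,5E)-3-methylhepta-1,5-dien-4-ol | C=C[C@H](C)[C@@H](O)/C=C/C | intermediate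
11 | (2R,3S)-2,3-dimethyloxirane-2-carboxylic 2,4,6-trichlorobenzoic anhydride [in situ] | O=C(OC(=O)c1c(Cl)cc(Cl)cc1Cl)[C@]1(C)O[C@H]1C | intermediate
12 | (3S,4S,5E)-3-methylhepta-1,5-dien-4-yl (2R,3S)-2,3-dimethyloxirane-2-carboxylate | C=C[C@H](C)[C@@H](OC(=O)[C@]1(C)O[C@H]1C)/C=C/C | intermediate
13 | (3S,4R,5E)-1-(9-borabicyclo[3.3.1]nonan-9-yl)-3-methylhept-5-en-4-yl (2R,3S)-2,3-dimethyloxirane-2-carboxylate [in situ] | C1CCC2CCCC1B2CC[C@H](C)[C@@H](OC(=O)[C@]3(C)O[C@H]3C)/C=C/C | intermediate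
14 | (3S,4R,5E)-1-hydroxy-3-methylhept-5-en-4-yl (2R,3S)-2,3-dimethyloxirane-2-carboxylate | OCC[C@H](C)[C@@H](OC(=O)[C@]1(C)O[C@H]1C)/C=C/C | intermediate
15 | (3S,4R,5E)-3-methyl-1-[(triethylsilyl)oxy]hept-5-en-4-yl (2R,3S)-2,3-dimethyloxirane-2-carboxylate | CC[Si](CC)(CC)OCC[C@H](C)[C@@H](OC(=O)[C@]1(C)O[C@H]1C)/C=C/C | intermediate
16 | (1R,2S)-2-methyl-1-(5-methyl-1,2,4-trioxolan-3-yl)-4-[(triethylsilyl)oxy]butyl (2R,3S)-2,3-dimethyloxirane-2-carboxylate [in situ; trioxolane centres mixed] | CC[Si](CC)(CC)OCC[C@H](C)[C@@H](OC(=O)[C@]1(C)O[C@H]1C)C1OOC(C)O1 | intermediate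
17 | (2R,3S)-3-methyl-1-oxo-5-[(triethylsilyl)oxy]pentan-2-yl (2R,3S)-2,3-dimethyloxirane-2-carboxylate | CC[Si](CC)(CC)OCC[C@H](C)[C@@H](OC(=O)[C@]1(C)O[C@H]1C)C=O | intermediate
18 | (2R)-2-(chloromethyl)oxirane | ClC[C@H]1CO1 | starting material
19 | ethynyl(trimethyl)silane | C#C[Si](C)(C)C | starting material
20 | lithium (trimethylsilyl)acetylide [in situ] | [Li]C#C[Si](C)(C)C | intermediate
21 | (2R)-1-chloro-5-(trimethylsilyl)pent-4-yn-2-ol | ClC[C@H](O)CC#C[Si](C)(C)C | intermediate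
22 | trimethyl{3-[(2R)-oxiran-2-yl]prop-1-yn-1-yl}silane [in situ] | C[Si](C)(C)C#CC[C@@H]1CO1 | intermediate
23 | (3R)-6-(trimethylsilyl)hex-1-en-5-yn-3-ol | C=C[C@H](O)CC#C[Si](C)(C)C | intermediate
24 | (3R)-hex-1-en-5-yn-3-ol | C=C[C@H](O)CC#C | intermediate
25 | dimethylaluminium (3R)-hex-1-en-5-yn-3-olate [in situ] | C=C[C@H](O[Al](C)C)CC#C | intermediate
26 | dimethylaluminium (3R,5E)-6-(dimethylalumanyl)-5-methylhexa-1,5-dien-3-olate [in situ] | C=C[C@H](O[Al](C)C)C/C(C)=C/[Al](C)C | intermediate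
27 | (6R)-6-ethenyl-2,4-dimethyl-5,6-dihydro-2H-1,2-oxaluminine [in situ] | C=C[C@H]1CC(C)=C[Al](C)O1 | intermediate
28 | (3R,5Z)-6-iodo-5-methylhexa-1,5-dien-3-ol | C=C[C@H](O)C/C(C)=C\I | intermediate
29 | 2-(bromomethyl)prop-2-enoic acid | C=C(CBr)C(=O)O | starting material
30 | 2-(bromomethyl)prop-2-enoic N,N'-diisopropylcarbamimidic anhydride [in situ] | C=C(CBr)C(=O)OC(=NC(C)C)NC(C)C | intermediate
31 | (3R,5Z)-6-iodo-5-methylhexa-1,5-dien-3-yl 2-(bromomethyl)prop-2-enoate | C=C[C@H](OC(=O)C(=C)CBr)C/C(C)=C\I | intermediate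
32 | (5R)-3-(bromomethyl)-5-[(2Z)-3-iodo-2-methylprop-2-en-1-yl]furan-2(5H)-one | O=C1O[C@H](C/C(C)=C\I)C=C1CBr | intermediate
33 | dichloro({(5R)-5-[(2Z)-3-iodo-2-methylprop-2-en-1-yl]-2-oxo-2,5-dihydrofuran-3-yl}methyl)chromium [in situ; trivalent chromium, chiral ligand omitted] | Cl[Cr](Cl)CC1=C[C@@H](C/C(C)=C\I)OC1=O | intermediate
34 | (1R,2R,3S)-1-{(2R,3S)-2-[(2Z)-3-iodo-2-methylprop-2-en-1-yl]-4-methylidene-5-oxooxolan-3-yl}-3-methyl-1,5-bis[(triethylsilyl)oxy]pentan-2-yl (2R,3S)-2,3-dimethyloxirane-2-carboxylate | C=C1C(=O)O[C@H](C/C(C)=C\I)[C@H]1[C@@H](O[Si](CC)(CC)CC)[C@H](OC(=O)[C@]2(C)O[C@H]2C)[C@@H](C)CCO[Si](CC)(CC)CC | intermediate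
35 | (1R,2R,3S)-1-{(2R,3S)-2-[(2Z)-3-iodo-2-methylprop-2-en-1-yl]-4-methylidene-5-oxooxolan-3-yl}-3-methyl-5-oxo-1-[(triethylsilyl)oxy]pentan-2-yl (2R,3S)-2,3-dimethyloxirane-2-carboxylate | C=C1C(=O)O[C@H](C/C(C)=C\I)[C@H]1[C@@H](O[Si](CC)(CC)CC)[C@H](OC(=O)[C@]2(C)O[C@H]2C)[C@@H](C)CC=O | intermediate
36 | (Z)-alkenyl(dichloro)chromium formed from 35 by exchange of iodine for chromium [in situ; trivalent chromium] | C=C1C(=O)O[C@H](C/C(C)=C\[Cr](Cl)Cl)[C@H]1[C@@H](O[Si](CC)(CC)CC)[C@H](OC(=O)[C@]2(C)O[C@H]2C)[C@@H](C)CC=O | intermediate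
37 | (3aS,4R,5R,6S,9Z,11aR)-8-hydroxy-6,10-dimethyl-3-methylidene-2-oxo-4-[(triethylsilyl)oxy]-2,3,3a,4,5,6,7,8,11,11a-decahydrocyclodeca[b]furan-5-yl (2R,3S)-2,3-dimethyloxirane-2-carboxylate (C8 epimers) | C=C1C(=O)O[C@@H]2C/C(C)=C\C(O)C[C@H](C)[C@@H](OC(=O)[C@]3(C)O[C@H]3C)[C@H](O[Si](CC)(CC)CC)[C@@H]12 | intermediate
38 | (3aS,4R,5R,6S,9Z,11aR)-6,10-dimethyl-3-methylidene-2,8-dioxo-4-[(triethylsilyl)oxy]-2,3,3a,4,5,6,7,8,11,11a-decahydrocyclodeca[b]furan-5-yl (2R,3S)-2,3-dimethyloxirane-2-carboxylate | C=C1C(=O)O[C@@H]2C/C(C)=C\C(=O)C[C@H](C)[C@@H](OC(=O)[C@]3(C)O[C@H]3C)[C@H](O[Si](CC)(CC)CC)[C@@H]12 | intermediate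
39 | (3aR,4R,5R,6S,9Z,11aR)-4-hydroxy-6,10-dimethyl-3-methylidene-2,8-dioxo-2,3,3a,4,5,6,7,8,11,11a-decahydrocyclodeca[b]furan-5-yl (2R,3S)-2,3-dimethyloxirane-2-carboxylate | C=C1C(=O)O[C@@H]2C/C(C)=C\C(=O)C[C@H](C)[C@@H](OC(=O)[C@]3(C)O[C@H]3C)[C@H](O)[C@@H]12 | target

**Totals and risks**

Total step count: 18.
Longest linear sequence: 11 steps (8–13, then 14–18; the sequence 1, 2, 4–7, 14–18 is equally long).

Most likely to fail:

1. Step 14 (the proposed new allylation). Risks are incomplete override of the aldehyde's Felkin bias, slow turnover with Et3SiCl, and chloride attack on the glycidic ester. The fallback uses known chelation-controlled chemistry and installs the ester afterwards; it sets out from 10 (with 32 and 3) and returns at 34. Dienol 10 is protected (NaH, 4-methoxybenzyl chloride, DMF) as 1-methoxy-4-({[(3S,4S,5E)-3-methylhepta-1,5-dien-4-yl]oxy}methyl)benzene F1. Hydroboration (9-BBN-H; H2O2, NaOH) gives (3S,4R,5E)-4-[(4-methoxybenzyl)oxy]-3-methylhept-5-en-1-ol F2, and Et3SiCl/imidazole gives triethyl({(3S,4R,5E)-4-[(4-methoxybenzyl)oxy]-3-methylhept-5-en-1-yl}oxy)silane F3. Cleavage with OsO4 (cat.), NaIO4 and 2,6-lutidine gives (2R,3S)-2-[(4-methoxybenzyl)oxy]-3-methyl-5-[(triethylsilyl)oxy]pentanal F4. The allylzinc bromide from 32 and Zn dust in THF adds to F4 with the ether oxygen chelated to zinc, so chelation, the chair and the anti approach all favour the syn diol, (4R,5R)-4-{(1R,2R,3S)-1-hydroxy-2-[(4-methoxybenzyl)oxy]-3-methyl-5-[(triethylsilyl)oxy]pentyl}-5-[(2Z)-3-iodo-2-methylprop-2-en-1-yl]-3-methylideneoxolan-2-one F5. Et3SiOTf/2,6-lutidine gives (4S,5R)-4-{(1R,2R,3S)-2-[(4-methoxybenzyl)oxy]-3-methyl-1,5-bis[(triethylsilyl)oxy]pentyl}-5-[(2Z)-3-iodo-2-methylprop-2-en-1-yl]-3-methylideneoxolan-2-one F6. DDQ in CH2Cl2/pH 7 buffer gives (4S,5R)-4-{(1R,2R,3S)-2-hydroxy-3-methyl-1,5-bis[(triethylsilyl)oxy]pentyl}-5-[(2Z)-3-iodo-2-methylprop-2-en-1-yl]-3-methylideneoxolan-2-one F7. Yamaguchi esterification of F7 with 3 (through 11) gives 34.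

2. Step 16 (ten-membered Nozaki–Hiyama–Kishi closure). Risks are oligomerisation, a sluggish trisubstituted alkenyl iodide, and reduction of the glycidic ester by excess divalent chromium. The fallback closes the same bond at the ketone oxidation level by a palladium-catalysed acyl–alkenyl coupling; it sets out from 35 and returns at 38, so step 17 is not needed. Pinnick oxidation (NaClO2, NaH2PO4, 2-methylbut-2-ene) gives (3S,4R,5R)-4-{[(2R,3S)-2,3-dimethyloxirane-2-carbonyl]oxy}-5-{(2R,3S)-2-[(2Z)-3-iodo-2-methylprop-2-en-1-yl]-4-methylidene-5-oxooxolan-3-yl}-3-methyl-5-[(triethylsilyl)oxy]pentanoic acid F8. EtSH, dicyclohexylcarbodiimide and DMAP give its S-ethyl thioester F9. Me3SnSnMe3 with Pd(PPh3)4 in toluene at 80 °C exchanges iodine for tin to give the (Z)-alkenyl(trimethyl)stannane S-ethyl thioester F10. Intramolecular Liebeskind–Srogl coupling (Pd2(dba)3, tri(2-furyl)phosphine, copper thiophene-2-carboxylate, THF, 0.002 M) gives 38 with retention of the Z geometry.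

3. Step 11 (anti-carbometalation of an enynol). Risks are that the vinyl group or the allylic alkoxide does not survive three days at reflux with Me3Al, or that isomerisation is incomplete. The fallback carbometalates before the vinyl group exists; it sets out from 21 and returns at 28. Bu4NF buffered with AcOH (THF, 0 °C) gives (2R)-1-chloropent-4-yn-2-ol F11. The same Negishi sequence (Me3Al, Cp2ZrCl2, ClCH2CH2Cl, reflux; I2) on this simple homopropargylic alcohol gives (2R,4Z)-1-chloro-5-iodo-4-methylpent-4-en-2-ol F12. Preformed dimethylsulfonium methylide (no free n-BuLi) closes it to (2R)-2-[(2Z)-3-iodo-2-methylprop-2-en-1-yl]oxirane F13, which is not isolated and is opened in the same flask to 28.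

**Further compounds**

F1 | step 14 | 1-methoxy-4-({[(3S,4S,5E)-3-methylhepta-1,5-dien-4-yl]oxy}methyl)benzene | C=C[C@H](C)[C@@H](OCc1ccc(OC)cc1)/C=C/C
F2 | step 14 | (3S,4R,5E)-4-[(4-methoxybenzyl)oxy]-3-methylhept-5-en-1-ol | OCC[C@H](C)[C@@H](OCc1ccc(OC)cc1)/C=C/C
F3 | step 14 | triethyl({(3S,4R,5E)-4-[(4-methoxybenzyl)oxy]-3-methylhept-5-en-1-yl}oxy)silane | CC[Si](CC)(CC)OCC[C@H](C)[C@@H](OCc1ccc(OC)cc1)/C=C/C
F4 | step 14 | (2R,3S)-2-[(4-methoxybenzyl)oxy]-3-methyl-5-[(triethylsilyl)oxy]pentanal | CC[Si](CC)(CC)OCC[C@H](C)[C@@H](OCc1ccc(OC)cc1)C=O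
F5 | step 14 | (4R,5R)-4-{(1R,2R,3S)-1-hydroxy-2-[(4-methoxybenzyl)oxy]-3-methyl-5-[(triethylsilyl)oxy]pentyl}-5-[(2Z)-3-iodo-2-methylprop-2-en-1-yl]-3-methylideneoxolan-2-one | C=C1C(=O)O[C@H](C/C(C)=C\I)[C@H]1[C@@H](O)[C@H](OCc2ccc(OC)cc2)[C@@H](C)CCO[Si](CC)(CC)CC
F6 | step 14 | (4S,5R)-4-{(1R,2R,3S)-2-[(4-methoxybenzyl)oxy]-3-methyl-1,5-bis[(triethylsilyl)oxy]pentyl}-5-[(2Z)-3-iodo-2-methylprop-2-en-1-yl]-3-methylideneoxolan-2-one | C=C1C(=O)O[C@H](C/C(C)=C\I)[C@H]1[C@@H](O[Si](CC)(CC)CC)[C@H](OCc2ccc(OC)cc2)[C@@H](C)CCO[Si](CC)(CC)CC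
F7 | step 14 | (4S,5R)-4-{(1R,2R,3S)-2-hydroxy-3-methyl-1,5-bis[(triethylsilyl)oxy]pentyl}-5-[(2Z)-3-iodo-2-methylprop-2-en-1-yl]-3-methylideneoxolan-2-one | C=C1C(=O)O[C@H](C/C(C)=C\I)[C@H]1[C@@H](O[Si](CC)(CC)CC)[C@H](O)[C@@H](C)CCO[Si](CC)(CC)CC
F8 | step 16 | (3S,4R,5R)-4-{[(2R,3S)-2,3-dimethyloxirane-2-carbonyl]oxy}-5-{(2R,3S)-2-[(2Z)-3-iodo-2-methylprop-2-en-1-yl]-4-methylidene-5-oxooxolan-3-yl}-3-methyl-5-[(triethylsilyl)oxy]pentanoic acid | C=C1C(=O)O[C@H](C/C(C)=C\I)[C@H]1[C@@H](O[Si](CC)(CC)CC)[C@H](OC(=O)[C@]2(C)O[C@H]2C)[C@@H](C)CC(=O)O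
F9 | step 16 | S-ethyl thioester of F8 | C=C1C(=O)O[C@H](C/C(C)=C\I)[C@H]1[C@@H](O[Si](CC)(CC)CC)[C@H](OC(=O)[C@]2(C)O[C@H]2C)[C@@H](C)CC(=O)SCC
F10 | step 16 | S-ethyl thioester of F8 with the iodine replaced by trimethylstannyl, (Z) | C=C1C(=O)O[C@H](C/C(C)=C\[Sn](C)(C)C)[C@H]1[C@@H](O[Si](CC)(CC)CC)[C@H](OC(=O)[C@]2(C)O[C@H]2C)[C@@H](C)CC(=O)SCC
F11 | step 11 | (2R)-1-chloropent-4-yn-2-ol | ClC[C@H](O)CC#C
F12 | step 11 | (2R,4Z)-1-chloro-5-iodo-4-methylpent-4-en-2-ol | ClC[C@H](O)C/C(C)=C\I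
F13 | step 11 | (2R)-2-[(2Z)-3-iodo-2-methylprop-2-en-1-yl]oxirane | I/C=C(C)\C[C@@H]1CO1
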